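**Strategy.** The route rests on the aryl–C2 bond of the dihydropyranone ring. C2 lies β to the C4 carbonyl (O1–C2–C3–C4), so this bond is made by a Rh/(S)-BINAP-catalysed asymmetric 1,4-addition of the B-ring arylzinc to a flat, achiral 8-prenylchromone, with Me3SiCl capture of the enolate. One operation joins both halves, sets C2 and delivers C3 as an enol silane carbon, ready for anti-selective Rubottom oxygenation to the trans 3-ol. The precursor is 7-methoxy-5-(methoxymethoxy)-8-prenylchromone, whose prenyl group is placed by a para-Claisen–Cope shift of the 5-O-prenyl ether.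

Key step: step 6

Remark: flavan numbering (O1, C2, C3, C4, C4a, C5–C8, C8a; B ring C1'–C6') is used for all bicyclic compounds. The Re-face sense of (S)-BINAP is assigned by analogy with Rh/BINAP arylations of cyclic enones; the antipodal ligand would be used should the sense prove opposite.

Step 1
Reactants: 1 2',6'-dihydroxy-4'-methoxyacetophenone; 2 prenyl bromide (1-bromo-3-methylbut-2-ene)
Product: 3 1-[2-hydroxy-4-methoxy-6-(3-methylbut-2-enyloxy)phenyl]ethanone
Conditions: K2CO3 (1.5 equiv), 2 (1.05 equiv), acetone, reflux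
Reagents that add atoms: none
Why: Williamson etherification; once one hydroxyl of the symmetric 2,6-dihydroxyaryl ketone is alkylated, the other is held in a strong hydrogen bond to the carbonyl and resists a second alkylation, so the mono-ether should predominate.

Step 2
Reactants: 3 1-[2-hydroxy-4-methoxy-6-(3-methylbut-2-enyloxy)phenyl]ethanone
Product: 5 7-methoxy-5-(3-methylbut-2-enyloxy)-4H-chromen-4-one, via enaminone 4 (not isolated)
Conditions: Me2NCH(OMe)2 (3 equiv), toluene, 100 °C; concentrate; AcOH, 80 °C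
Reagents that add atoms: N,N-dimethylformamide dimethyl acetal, COC(OC)N(C)C
Why: Enaminone formation at the acetyl methyl group, then acid-promoted conjugate addition of the chelated hydroxyl and loss of dimethylamine (6-endo closure), is the standard chromone annulation, and the weak acid and moderate temperature should leave the prenyl ether intact.

Step 3
Reactants: 5 7-methoxy-5-(3-methylbut-2-enyloxy)-4H-chromen-4-one
Product: 8 5-hydroxy-7-methoxy-8-(3-methylbut-2-enyl)-4H-chromen-4-one, via ortho-dienone 6 (not isolated), via para-dienone 7 (not isolated)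
Conditions: Eu(fod)3 (10 mol %), NaHCO3, PhCl, 85 °C
Reagents that add atoms: none
Why: A Eu(III)-accelerated aromatic Claisen rearrangement ([3,3], O5 to C6, giving the 1,1-dimethylallyl dienone 6) is followed by a Cope rearrangement ([3,3], C6 to C8, restoring the linear prenyl group in 7) and enolisation, so the prenyl group should end para to O5 at C8 with the 5-OH freed (para-Claisen–Cope sequence).

Step 4
Reactants: 8 5-hydroxy-7-methoxy-8-(3-methylbut-2-enyl)-4H-chromen-4-one
Product: 9 7-methoxy-5-(methoxymethoxy)-8-(3-methylbut-2-enyl)-4H-chromen-4-one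
Conditions: NaH, MOMCl, DMF, 0 °C → rt
Reagents that add atoms: chloromethyl methyl ether, COCCl
Why: Deprotonation with NaH breaks the O5–H···O=C4 chelate and the phenoxide is O-alkylated by MOMCl (MOM protection), masking the acidic proton that would otherwise quench the arylzinc reagent of step 6.

Step 5
Reactants: 10 4-bromo-2-methoxyphenol
Product: 11 4-bromo-2-methoxy-1-(methoxymethoxy)benzene
Conditions: MOMCl, i-Pr2NEt, CH2Cl2, 0 °C → rt
Reagents that add atoms: chloromethyl methyl ether, COCCl
Why: Standard MOM protection of a phenol under amine base gives an aryl bromide whose only reactive site toward n-BuLi is the C–Br bond.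

Step 6
Reactants: 9 7-methoxy-5-(methoxymethoxy)-8-(3-methylbut-2-enyl)-4H-chromen-4-one; 11 4-bromo-2-methoxy-1-(methoxymethoxy)benzene
Product: 14 trimethyl{[(2S)-7-methoxy-2-[3-methoxy-4-(methoxymethoxy)phenyl]-5-(methoxymethoxy)-8-(3-methylbut-2-enyl)-2H-chromen-4-yl]oxy}silane, via aryllithium 12 (not isolated), via arylzinc chloride 13 (not isolated)
Conditions: 11 (1.5 equiv), n-BuLi, THF, −78 °C; ZnCl2, −78 °C → rt; then 9, [RhCl(C2H4)2]2 (1.5 mol %), (S)-BINAP (3.3 mol %), Me3SiCl (1.5 equiv), THF, 20 °C; cold aq NaHCO3/pentane work-up, used crude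
Reagents that add atoms: chlorotrimethylsilane, C[Si](C)(C)Cl
Why: Br/Li exchange and transmetalation to zinc give 13; Zn-to-Rh transmetalation forms an aryl–Rh(I)–BINAP species that inserts the C2=C3 bond of chromone 9 (syn carbometalation, aryl to C2), and the resulting Rh oxa-π-allyl is silylated on oxygen by Me3SiCl, releasing 14 and Rh–Cl for the next turnover. The closest known reaction types are the Rh/BINAP-catalysed asymmetric 1,4-addition of arylzinc chlorides with Me3SiCl to 4-quinolones and 2,3-dihydro-4-pyridones, and the Rh-catalysed asymmetric 1,4-arylation of chromones with arylboronic acids (Hayashi–Miyaura reaction). No ring is closed. The C2 stereocentre is set by the catalyst: (S)-BINAP is expected to deliver the aryl group to the Re face of C2, which is 2S here and becomes 2R in the target once C3 carries oxygen. The step needs 1,4- over 1,2-addition and no reaction at the prenyl olefin: the aryl–Rh species adds only to the polarised enone, the unactivated trisubstituted olefin should not insert, and silyl capture masks the ketone, so neither a second arylation nor retro-oxa-Michael opening (loss of C2 configuration) can follow.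

Step 7
Reactants: 14 trimethyl{[(2S)-7-methoxy-2-[3-methoxy-4-(methoxymethoxy)phenyl]-5-(methoxymethoxy)-8-(3-methylbut-2-enyl)-2H-chromen-4-yl]oxy}silane
Product: 17 (2R,3R)-3,5-dihydroxy-2-(4-hydroxy-3-methoxyphenyl)-7-methoxy-8-(3-methylbut-2-enyl)chroman-4-one, via siloxy epoxide 15 (not isolated), via bis-MOM dihydroflavonol 16 (not isolated)
Conditions: DMDO (1.05 equiv, acetone solution), CH2Cl2, −78 → 0 °C; evaporate; HCl (1 M in MeOH), rt → 40 °C
Reagents that add atoms: dimethyldioxirane, CC1(C)OO1
Why: Rubottom oxidation: DMDO should epoxidise the enol silane, by far the most electron-rich olefin (the prenyl olefin reacts much more slowly at −78 °C), from the face anti to the C2 aryl group; acid then opens the siloxy epoxide to the α-hydroxy ketone with the C3–O bond intact (3-OH trans to the aryl group, 2R,3R), and methanolysis of the two MOM acetals frees 5-OH and 4'-OH, the prenyl group having no neighbouring free hydroxyl to cyclise onto.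

**Compound list**

1 | 2',6'-dihydroxy-4'-methoxyacetophenone | CC(=O)c1c(O)cc(OC)cc1O | starting material
2 | prenyl bromide (1-bromo-3-methylbut-2-ene) | CC(C)=CCBr | starting material
3 | 1-[2-hydroxy-4-methoxy-6-(3-methylbut-2-enyloxy)phenyl]ethanone | CC(=O)c1c(O)cc(OC)cc1OCC=C(C)C | intermediate
4 | (E)-3-(dimethylamino)-1-[2-hydroxy-4-methoxy-6-(3-methylbut-2-enyloxy)phenyl]prop-2-en-1-one (enaminone, formed in the flask) | CN(C)/C=C/C(=O)c1c(O)cc(OC)cc1OCC=C(C)C | intermediate
5 | 7-methoxy-5-(3-methylbut-2-enyloxy)-4H-chromen-4-one | COc1cc(OCC=C(C)C)c2c(=O)ccoc2c1 | intermediate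
6 | 7-methoxy-6-(2-methylbut-3-en-2-yl)-6H-chromene-4,5-dione (ortho-dienone, racemic, formed in the flask) | COC1=CC2=C(C(=O)C=CO2)C(=O)C1C(C)(C)C=C | intermediate
7 | 7-methoxy-8-(3-methylbut-2-enyl)-8H-chromene-4,5-dione (para-dienone, racemic, formed in the flask) | COC1=CC(=O)C2=C(OC=CC2=O)C1CC=C(C)C | intermediate
8 | 5-hydroxy-7-methoxy-8-(3-methylbut-2-enyl)-4H-chromen-4-one | COc1cc(O)c2c(=O)ccoc2c1CC=C(C)C | intermediate
9 | 7-methoxy-5-(methoxymethoxy)-8-(3-methylbut-2-enyl)-4H-chromen-4-one | COCOc1cc(OC)c(CC=C(C)C)c2occc(=O)c12 | intermediate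
10 | 4-bromo-2-methoxyphenol | COc1cc(Br)ccc1O | starting material
11 | 4-bromo-2-methoxy-1-(methoxymethoxy)benzene | COCOc1ccc(Br)cc1OC | intermediate
12 | [3-methoxy-4-(methoxymethoxy)phenyl]lithium (formed in the flask) | [Li]c1ccc(OCOC)c(OC)c1 | intermediate
13 | [3-methoxy-4-(methoxymethoxy)phenyl]zinc chloride (formed in the flask) | Cl[Zn]c1ccc(OCOC)c(OC)c1 | intermediate
14 | trimethyl{[(2S)-7-methoxy-2-[3-methoxy-4-(methoxymethoxy)phenyl]-5-(methoxymethoxy)-8-(3-methylbut-2-enyl)-2H-chromen-4-yl]oxy}silane | COc1cc([C@H]2Oc3c(CC=C(C)C)c(OC)cc(OCOC)c3C(O[Si](C)(C)C)=C2)ccc1OCOC | intermediate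
15 | (2R,3R,4R)-3,4-epoxy-7-methoxy-2-[3-methoxy-4-(methoxymethoxy)phenyl]-5-(methoxymethoxy)-8-(3-methylbut-2-enyl)-4-(trimethylsilyloxy)chromane, epoxide oxygen anti to the C2 aryl group (formed in the flask) | COc1cc([C@H]2Oc3c(CC=C(C)C)c(OC)cc(OCOC)c3[C@]4(O[Si](C)(C)C)O[C@H]24)ccc1OCOC | intermediate
16 | (2R,3R)-3-hydroxy-7-methoxy-2-[3-methoxy-4-(methoxymethoxy)phenyl]-5-(methoxymethoxy)-8-(3-methylbut-2-enyl)chroman-4-one (formed in the flask) | COc1cc([C@H]2Oc3c(CC=C(C)C)c(OC)cc(OCOC)c3C(=O)[C@@H]2O)ccc1OCOC | intermediate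
17 | (2R,3R)-3,5-dihydroxy-2-(4-hydroxy-3-methoxyphenyl)-7-methoxy-8-(3-methylbut-2-enyl)chroman-4-one | COc1cc([C@H]2Oc3c(CC=C(C)C)c(OC)cc(O)c3C(=O)[C@@H]2O)ccc1O | target

**Step count.** Total: 7 steps. Longest linear sequence: 6 steps (1, 2, 3, 4, 6, 7).

**Steps most likely to fail**

1. Step 6 (key step). Aryl transfer may stall on the electron-rich, peri-substituted chromone, silyl capture may fail so that the product ketone reacts on, or facial selectivity may erode. Fallback: the C ring is built by oxa-Michael closure instead of conjugate arylation. Setting out from 9, aqueous NaOH in EtOH at reflux cleaves the pyranone (hydroxide addition at C2, retro-Claisen loss of formate) to 1-[2-hydroxy-4-methoxy-6-(methoxymethoxy)-3-(3-methylbut-2-enyl)phenyl]ethanone F1, in which only the hydroxyl next to the prenyl group is free. Aryllithium 12 (from 11 and n-BuLi) is quenched with DMF to give 3-methoxy-4-(methoxymethoxy)benzaldehyde F2. Claisen–Schmidt condensation of F1 with F2 (KOH, EtOH, rt) should give (E)-1-[2-hydroxy-4-methoxy-6-(methoxymethoxy)-3-(3-methylbut-2-enyl)phenyl]-3-[3-methoxy-4-(methoxymethoxy)phenyl]prop-2-en-1-one F3. A cinchona-derived bifunctional thiourea catalyst (quinine or quinidine series chosen for 2S) in toluene should close F3 by enantioselective 6-endo oxa-Michael addition to (2S)-7-methoxy-2-[3-methoxy-4-(methoxymethoxy)phenyl]-5-(methoxymethoxy)-8-(3-methylbut-2-enyl)chroman-4-one F4, to be enriched by crystallisation if needed. Soft enolisation (TMSOTf, Et3N, CH2Cl2, −78 → 0 °C) comes back to the route at 14.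

2. Step 7. The dioxirane may attack the prenyl olefin as well as the enol silane, or the enol silane may hydrolyse before oxidation. Fallback: epoxidation is replaced by enolate hydroxylation with an oxidant that leaves isolated olefins alone. Setting out from 14, MeLi (THF, −78 °C) releases the lithium enolate lithium (2S)-7-methoxy-2-[3-methoxy-4-(methoxymethoxy)phenyl]-5-(methoxymethoxy)-8-(3-methylbut-2-enyl)-2H-chromen-4-olate F5. Kept at −78 °C to avoid ring opening, F5 is hydroxylated at C3 anti to the aryl group by 2-(phenylsulfonyl)-3-phenyloxaziridine (Davis oxidation). A cold NH4Cl quench comes back to the route at 16, which is then isolated and deprotected with HCl in MeOH to 17.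

3. Step 3. The sigmatropic shift may stop at C6 as the 1,1-dimethylallyl isomer, or the prenyl ether may cleave. Fallback: the prenyl group is placed by cross-coupling on a ring with O5 already protected. Setting out from 1, MOMCl/i-Pr2NEt should give the mono-ether 1-[2-hydroxy-4-methoxy-6-(methoxymethoxy)phenyl]ethanone F6. DMF-DMA converts it to (E)-3-(dimethylamino)-1-[2-hydroxy-4-methoxy-6-(methoxymethoxy)phenyl]prop-2-en-1-one F7, which closes on mild acid treatment (AcOH, 40 °C) to 7-methoxy-5-(methoxymethoxy)-4H-chromen-4-one F8. N-Iodosuccinimide (DMF, rt) should iodinate the A ring at C8, the position favoured in chromones with O5 alkylated, to give 8-iodo-7-methoxy-5-(methoxymethoxy)-4H-chromen-4-one F9. Stille coupling with tributyl(3-methylbut-2-enyl)stannane (Pd(PPh3)4, DMF, 80 °C) installs the linear prenyl group and comes back to the route at 9.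

**Further compounds**

F1 | step 6 | 1-[2-hydroxy-4-methoxy-6-(methoxymethoxy)-3-(3-methylbut-2-enyl)phenyl]ethanone | CC(=O)c1c(O)c(CC=C(C)C)c(OC)cc1OCOC
F2 | step 6 | 3-methoxy-4-(methoxymethoxy)benzaldehyde | COCOc1ccc(C=O)cc1OC
F3 | step 6 | (E)-1-[2-hydroxy-4-methoxy-6-(methoxymethoxy)-3-(3-methylbut-2-enyl)phenyl]-3-[3-methoxy-4-(methoxymethoxy)phenyl]prop-2-en-1-one | COCOc1ccc(/C=C/C(=O)c2c(O)c(CC=C(C)C)c(OC)cc2OCOC)cc1OC
F4 | step 6 | (2S)-7-methoxy-2-[3-methoxy-4-(methoxymethoxy)phenyl]-5-(methoxymethoxy)-8-(3-methylbut-2-enyl)chroman-4-one | COc1cc([C@H]2Oc3c(CC=C(C)C)c(OC)cc(OCOC)c3C(=O)C2)ccc1OCOC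
F5 | step 7 | lithium (2S)-7-methoxy-2-[3-methoxy-4-(methoxymethoxy)phenyl]-5-(methoxymethoxy)-8-(3-methylbut-2-enyl)-2H-chromen-4-olate | COc1cc([C@H]2Oc3c(CC=C(C)C)c(OC)cc(OCOC)c3C(O[Li])=C2)ccc1OCOC
F6 | step 3 | 1-[2-hydroxy-4-methoxy-6-(methoxymethoxy)phenyl]ethanone | CC(=O)c1c(O)cc(OC)cc1OCOC
F7 | step 3 | (E)-3-(dimethylamino)-1-[2-hydroxy-4-methoxy-6-(methoxymethoxy)phenyl]prop-2-en-1-one | CN(C)/C=C/C(=O)c1c(O)cc(OC)cc1OCOC
F8 | step 3 | 7-methoxy-5-(methoxymethoxy)-4H-chromen-4-one | COCOc1cc(OC)cc2occc(=O)c12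
F9 | step 3 | 8-iodo-7-methoxy-5-(methoxymethoxy)-4H-chromen-4-one | COCOc1cc(OC)c(I)c2occc(=O)c12
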